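**Plan**
- Retrosynthesis: (i) cyclopentadiene is added back across C2=C3 of the dienone (forward: retro-Diels–Alder). (ii) The C2–allyl bond is cut (enolate allylation). (iii) The C4–C(alkenyl) bond and the C4–O–CH3 bond are cut together (alkenyllithium plus ketone, then MeOTf). (iv) The tricyclic enedione falls into 2-methoxy-1,4-benzoquinone and cyclopentadiene, and the alkenyl iodide goes back to 4-iodoveratrole and propyne.
- Enabling feature: in the six-membered ring, C1=O, C6 and C5–OMe form a vinylogous ester. The ring is therefore a 2-methoxy-1,4-benzoquinone in which only the carbonyl at C4 is ketone-like, and only the C2=C3 bond is dienophilic and can be parked in a norbornene ring.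
- Forward order: aryl propyne → (Z)-boronate → (E)-iodide; quinone + cyclopentadiene → endo adduct; union of the two halves at C4; allyl group at C2; loss of cyclopentadiene restores the dienone. The only ring that is built is temporary.
- Stereochemistry: a catalytic enantioselective Diels–Alder reaction sets four transient centres. The folded adduct relays them to C4 by convex-face attack, and cycloreversion erases the four and leaves (S)-C4. The E double bond comes from syn borylcupration and retentive B→I→Li→C exchanges.

Key step: step 5

Assumption: the sense of induction in step 4 follows the accepted model for oxazaborolidinium-bound quinones but is not proven for this pair. Both catalyst antipodes are available, and the one that gives the drawn adduct is used.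

**Step 1**
Reactants: 1 4-iodo-1,2-dimethoxybenzene; 2 propyne
Product: 3 1,2-dimethoxy-4-(prop-1-yn-1-yl)benzene
Conditions: PdCl2(PPh3)2 (2 mol %), CuI (4 mol %), Et3N, THF, rt
Reagents that add atoms: none
Why: Sonogashira coupling, in which oxidative addition of the aryl iodide is fast at room temperature and propyne is the only terminal alkyne present, so the aryl–C(sp) bond should form cleanly.

**Step 2**
Reactants: 3 1,2-dimethoxy-4-(prop-1-yn-1-yl)benzene
Product: 4 2-[(Z)-1-(3,4-dimethoxyphenyl)prop-1-en-2-yl]-4,4,5,5-tetramethyl-1,3,2-dioxaborolane (boron trans to the aryl ring)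
Conditions: B2pin2, CuCl (5 mol %), Xantphos (5 mol %), NaOt-Bu (10 mol %), MeOH (2 equiv), THF, rt
Reagents that add atoms: bis(pinacolato)diboron, CC1(C)OB(OC1(C)C)B1OC(C)(C)C(C)(C)O1
Why: Copper-catalysed borylcupration–protonolysis (formal hydroboration) of an aryl alkyl alkyne, in which Cu–Bpin adds syn with copper on the benzylic carbon and boron on the methyl-bearing carbon, and methanol replaces copper by hydrogen with retention.

**Step 3**
Reactants: 4 the (Z)-alkenylboronate
Product: 6 4-[(E)-2-iodoprop-1-en-1-yl]-1,2-dimethoxybenzene, via hydroxyboronate 5 (not isolated)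
Conditions: NaOH (aq), THF, 0 °C; then I2, 0 °C → rt
Reagents that add atoms: iodine, II
Why: Iododeboronation of an alkenylboronate by the base-first protocol, in which iodine attacks the preformed hydroxyboronate and C–B is replaced by C–I with retention of the double-bond geometry.

**Step 4**
Reactants: 7 2-methoxy-1,4-benzoquinone; 8 cyclopentadiene (freshly cracked from commercial dicyclopentadiene)
Product: 9 (1R,4S,4aR,8aS)-6-methoxy-1,4,4a,8a-tetrahydro-1,4-methanonaphthalene-5,8-dione (endo adduct)
Conditions: (S)-diphenylprolinol-derived B-(o-tolyl)oxazaborolidine·Tf2NH (10 mol %), CH2Cl2, −78 °C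
Reagents that add atoms: none
Why: Enantioselective Diels–Alder reaction of a quinone under cationic oxazaborolidine catalysis, in which only the unsubstituted C5=C6 bond of 7 is dienophilic (C2=C3 is a vinylogous ester alkene), the endo rule fixes the relative configuration of the four new centres, and the catalyst, bound to the more basic vinylogous-ester carbonyl next to C5–H, shields one quinone face and so fixes the absolute configuration.

**Step 5**
Reactants: 6 the (E)-alkenyl iodide; 9 the endo adduct
Product: 12 (1S,4R,4aS,8S,8aR)-8-[(E)-1-(3,4-dimethoxyphenyl)prop-1-en-2-yl]-7,8-dimethoxy-1,4,4a,8a-tetrahydro-1,4-methanonaphthalen-5(8H)-one (alkenyl group exo, syn to H-4a and H-8a; 8-OMe endo), via alkenyllithium 10 (not isolated), via lithium alkoxide 11 (not isolated)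
Conditions: 6, t-BuLi (2 equiv), Et2O, −78 °C; then 9, Et2O/toluene, −78 °C; then MeOTf, −78 → 0 °C
Reagents that add atoms: methyl trifluoromethanesulfonate, COS(=O)(=O)C(F)(F)F
Why: Iodine–lithium exchange gives the configurationally stable alkenyllithium 10, which adds 1,2 to the C5 ketone of 9 (C4 of the target), and the lithium alkoxide 11 is methylated in the same flask, so the C4–C(alkenyl) bond, the C4–OMe ether and the only lasting stereocentre arise in one operation. The closest known reaction types are the 1,2-addition of organolithium reagents to endo cyclopentadiene–quinone adducts (retro-Diels–Alder, "transient chirality" strategy) and the addition–O-alkylation sequence that turns quinone monoketals into p-quinol ethers. No ring is closed. The new quaternary centre is controlled by the folded endo tricycle: the lower face of the enedione ring lies over the norbornene C2=C3 bridge, so the nucleophile enters from the open convex face, syn to H-4a and H-8a, the oxygen is pushed to the endo side, and this corresponds to (S) at C4 of the target. The step needs carbonyl selectivity, which the substrate secures because C8=O is deactivated as a vinylogous ester (C8–C7=C6–OMe) whereas C5=O is only an α-methoxy enone ketone, and the hard lithium reagent at −78 °C favours 1,2- over 1,4-addition. Masking the quinone C=C bond also removes the electron-transfer side reactions of a free quinone.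

**Step 6**
Reactants: 12 the tricyclic methyl ether; 13 allyl bromide
Product: 15 (1S,4R,4aS,8S,8aR)-4a-allyl-8-[(E)-1-(3,4-dimethoxyphenyl)prop-1-en-2-yl]-7,8-dimethoxy-1,4,4a,8a-tetrahydro-1,4-methanonaphthalen-5(8H)-one, via lithium enolate 14 (not isolated)
Conditions: LDA, THF, −78 °C; then 13, DMPU, −78 → 0 °C
Reagents that add atoms: none
Why: Stork–Danheiser-type α′-alkylation of a vinylogous ester, in which H-4a is the only enolisable hydrogen, the enolate can be attacked only on its exo face because a trans fusion to the norbornene is impossible, and any O-allyl dienol ether formed beside the product would be carried to the same compound by Claisen rearrangement on warming.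

**Step 7**
Reactants: 15 the allylated tricycle
Product: 16 (4S)-2-allyl-4-[(E)-1-(3,4-dimethoxyphenyl)prop-1-en-2-yl]-4,5-dimethoxycyclohexa-2,5-dien-1-one (target)
Conditions: 1,2-dichlorobenzene, 180 °C, argon sweep
Reagents that add atoms: none
Why: Retro-Diels–Alder reaction, driven by loss of volatile cyclopentadiene, by relief of the 1,3-strain between the allyl and alkenyl groups on the crowded convex face and by the gain of the cross-conjugated dienone; it erases the four transient stereocentres and leaves C4, which is not part of the breaking bonds, untouched.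

**Compound list**
1 | 4-iodo-1,2-dimethoxybenzene | COc1ccc(I)cc1OC | starting material
2 | propyne | CC#C | starting material
3 | 1,2-dimethoxy-4-(prop-1-yn-1-yl)benzene | CC#Cc1ccc(OC)c(OC)c1 | intermediate
4 | 2-[(Z)-1-(3,4-dimethoxyphenyl)prop-1-en-2-yl]-4,4,5,5-tetramethyl-1,3,2-dioxaborolane | CC1(C)OB(OC1(C)C)/C(C)=C/c1ccc(OC)c(OC)c1 | intermediate
5 | sodium hydroxyboronate of 4 (not isolated) | [Na+].O[B-]1(OC(C)(C)C(C)(C)O1)/C(C)=C/c1ccc(OC)c(OC)c1 | intermediate
6 | 4-[(E)-2-iodoprop-1-en-1-yl]-1,2-dimethoxybenzene | I/C(C)=C/c1ccc(OC)c(OC)c1 | intermediate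
7 | 2-methoxy-1,4-benzoquinone | COC1=CC(=O)C=CC1=O | starting material
8 | cyclopentadiene | C1C=CC=C1 | starting material
9 | (1R,4S,4aR,8aS)-6-methoxy-1,4,4a,8a-tetrahydro-1,4-methanonaphthalene-5,8-dione | COC1=CC(=O)[C@@H]2[C@H](C1=O)[C@@H]3C=C[C@H]2C3 | intermediate
10 | [(Z)-1-(3,4-dimethoxyphenyl)prop-1-en-2-yl]lithium, Li trans to aryl (not isolated) | [Li]/C(C)=C/c1ccc(OC)c(OC)c1 | intermediate
11 | lithium alkoxide of the C8 carbinol (not isolated) | COC1=CC(=O)[C@@H]2[C@H]([C@]1([O-])/C(C)=C/c4ccc(OC)c(OC)c4)[C@@H]3C=C[C@H]2C3.[Li+] | intermediate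
12 | (1S,4R,4aS,8S,8aR)-8-[(E)-1-(3,4-dimethoxyphenyl)prop-1-en-2-yl]-7,8-dimethoxy-1,4,4a,8a-tetrahydro-1,4-methanonaphthalen-5(8H)-one | COC1=CC(=O)[C@@H]2[C@H]([C@]1(OC)/C(C)=C/c4ccc(OC)c(OC)c4)[C@@H]3C=C[C@H]2C3 | intermediate
13 | allyl bromide | C=CCBr | starting material
14 | lithium C5–C4a enolate of 12 (not isolated) | COC1=CC([O-])=C2[C@H]([C@]1(OC)/C(C)=C/c4ccc(OC)c(OC)c4)[C@@H]3C=C[C@H]2C3.[Li+] | intermediate
15 | (1S,4R,4aS,8S,8aR)-4a-allyl-8-[(E)-1-(3,4-dimethoxyphenyl)prop-1-en-2-yl]-7,8-dimethoxy-1,4,4a,8a-tetrahydro-1,4-methanonaphthalen-5(8H)-one | COC1=CC(=O)[C@]2(CC=C)[C@H]([C@]1(OC)/C(C)=C/c4ccc(OC)c(OC)c4)[C@@H]3C=C[C@H]2C3 | intermediate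
16 | (4S)-2-allyl-4-[(E)-1-(3,4-dimethoxyphenyl)prop-1-en-2-yl]-4,5-dimethoxycyclohexa-2,5-dien-1-one | C=CCC1=C[C@](OC)(/C(C)=C/c2ccc(OC)c(OC)c2)C(OC)=CC1=O | target

**Totals**
Total step count: 7. Longest linear sequence: 6 (steps 1, 2, 3, 5, 6, 7).

**Steps most likely to fail**

1. Step 5.
   - What may go wrong: the basic alkenyllithium may deprotonate the acidic ring-fusion hydrogens of the enedione, which leads to aromatisation on work-up. O-methylation of the alkoxide buried in the concave pocket may also be slow.
   - Fallback, from 10 and 9, back at 15: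
     - 10 is transmetalated with anhydrous CeCl3 to the far less basic alkenylcerium reagent F1.
     - F1 is added to 9 and worked up with aqueous NH4Cl to give the free carbinol F2.
     - Double deprotonation (LDA, 2.2 equiv) and C-allylation with 13 gives the allylated carbinol F3.
     - F3 has no enolisable hydrogen left, so the hindered alkoxide can be forced to react (KH, MeI, THF/DMF) and gives 15.

2. Step 7.
   - What may go wrong: the product may be damaged by heat, through homolysis or ionisation of the triply allylic C4–OMe bond with loss of configuration, or cyclopentadiene may add back.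
   - Fallback, from 13 and 10, back at 16; the temporary ring is left out:
     - Commercial 3,4-dimethoxyphenol is O-allylated with 13 (K2CO3, acetone) to the allyl ether F4.
     - Claisen rearrangement (N,N-diethylaniline, 190 °C) gives 2-allyl-4,5-dimethoxyphenol F5.
     - PhI(OAc)2 in aqueous MeCN gives 2-allyl-5-methoxy-1,4-benzoquinone F6.
     - 10 adds at −78 °C to the C4 carbonyl of F6, because C1=O is a vinylogous ester and is flanked by the allyl group, and MeOTf traps the alkoxide to give the racemic dienone F7.
     - F7 is resolved by preparative HPLC on a chiral stationary phase to give 16.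

3. Step 6.
   - What may go wrong: deprotonation and C-alkylation at the tertiary α′ carbon may be sluggish, because this carbon lies 1,3-syn to the bulky alkenyl group on the same face.
   - Fallback, from 14, back at 15:
     - The enolate is trapped on oxygen with allyl chloroformate to give the allyl enol carbonate F8.
     - Pd(PPh3)4 in THF then brings about decarboxylative allylation (Tsuji type, π-allylpalladium/enolate recombination under neutral conditions) on the only open exo face and gives 15.

**Further compounds**
F1 | step 5 | dichloro[(E)-1-(3,4-dimethoxyphenyl)prop-1-en-2-yl]cerium (Ce trans to aryl) | Cl[Ce](Cl)/C(C)=C/c1ccc(OC)c(OC)c1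
F2 | step 5 | (1S,4R,4aS,8S,8aR)-8-[(E)-1-(3,4-dimethoxyphenyl)prop-1-en-2-yl]-8-hydroxy-7-methoxy-1,4,4a,8a-tetrahydro-1,4-methanonaphthalen-5(8H)-one | COC1=CC(=O)[C@@H]2[C@H]([C@]1(O)/C(C)=C/c4ccc(OC)c(OC)c4)[C@@H]3C=C[C@H]2C3
F3 | step 5 | (1S,4R,4aS,8S,8aR)-4a-allyl-8-[(E)-1-(3,4-dimethoxyphenyl)prop-1-en-2-yl]-8-hydroxy-7-methoxy-1,4,4a,8a-tetrahydro-1,4-methanonaphthalen-5(8H)-one | COC1=CC(=O)[C@]2(CC=C)[C@H]([C@]1(O)/C(C)=C/c4ccc(OC)c(OC)c4)[C@@H]3C=C[C@H]2C3
F4 | step 7 | 4-(allyloxy)-1,2-dimethoxybenzene | C=CCOc1ccc(OC)c(OC)c1
F5 | step 7 | 2-allyl-4,5-dimethoxyphenol | C=CCc1cc(OC)c(OC)cc1O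
F6 | step 7 | 2-allyl-5-methoxy-1,4-benzoquinone | C=CCC1=CC(=O)C(OC)=CC1=O
F7 | step 7 | racemic 2-allyl-4-[(E)-1-(3,4-dimethoxyphenyl)prop-1-en-2-yl]-4,5-dimethoxycyclohexa-2,5-dien-1-one | C=CCC1=CC(OC)(/C(C)=C/c2ccc(OC)c(OC)c2)C(OC)=CC1=O
F8 | step 6 | allyl enol carbonate of 12 (O-acylated C5–C4a enolate) | COC1=CC(OC(=O)OCC=C)=C2[C@H]([C@]1(OC)/C(C)=C/c4ccc(OC)c(OC)c4)[C@@H]3C=C[C@H]2C3
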